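**Plan**

- Locants (lignan numbering): ring A = O–C7–C8–C8′–C9′ and ring B = O–C7′–C8′–C8–C9 form the 3,7-dioxabicyclo[3.3.0]octane. The guaiacyl group sits on C7 and the phenylcoumaran (C7″ aryl-bearing, C8″, C9″H2OH) on C7′. The target is 7S,8S,7′S,8′S,7″S,8″S, i.e. both aryl groups endo on the furofuran and a 7″,8″-cis phenylcoumaran.
- Retrosynthetic cuts: three O–Si bonds; C9–H (from a C9 methyl acetal); C7–C8 together with the C7–O acetal link, which divides the molecule into a vanillin dimethyl acetal and a cis-2-aryl-3-(hydroxymethyl)-2,3-dihydrofuran; the ring B enol ether and C7′–C8′ back to an anti-aldol adduct of a pent-4-enoyl imide; C7″–C8″ back to an aryldiazoacetate.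
- What makes the key event possible: in ring B the unit O–C9=C8 is an enol ether whose nucleophilic β-carbon is C8. C7, flanked by the ring A oxygen and an electron-rich arene, is a stabilised oxocarbenium centre. The C8′–C9′H2–O tether holds C7 over C8, so ring A closes by the single bond C7–C8.
- Forward order: phenylcoumaran (rhodium carbenoid C–H insertion) → its C5 aldehyde → ring B (aldol, alkene cleavage to the lactol, dehydration) → ring A (key step) → C9 deoxygenation → desilylation.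
- Stereochemistry: C7″/C8″ from the chiral dirhodium carboxylate (kinetic cis insertion); C7′/C8′ from the oxazolidinone auxiliary (anti aldol, which becomes the cis ring B); C8 from the tether (cis ring fusion); C7 from kinetic endo closure on the E oxocarbenium ion.

Key step: step 16

**Remarks**

- Abbreviations: TIPS = triisopropylsilyl; ArG = 3-methoxy-4-(triisopropylsilyloxy)phenyl; Ar′ = (2S,3S)-7-methoxy-2-ArG-3-[(triisopropylsilyloxy)methyl]-2,3-dihydro-1-benzofuran-5-yl.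
- Assumption (step 7): the catalyst antipode that delivers the 2S (aryl-bearing carbon) cis ester is taken to be Rh2(R-PTTL)4; should the sense of induction be opposite, Rh2(S-PTTL)4 is used with no other change.
- Assumption (step 12): the magnesium-chelated Z-enolate of the (S)-4-benzyl imide is taken to react on the face used in its alkylations, giving the (2R,3S)-anti adduct; should the sense be opposite, the (R)-auxiliary is used.

**Route**

Step 1
Reactants: 1 vanillin (4-hydroxy-3-methoxybenzaldehyde)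
Product: 2 3-methoxy-4-(triisopropylsilyloxy)benzaldehyde
Conditions: TIPSCl, imidazole, DMF, rt
Reagents that add atoms: triisopropylsilyl chloride, CC(C)[Si](Cl)(C(C)C)C(C)C
Why: Imidazole-promoted silylation of the phenol should install an aryl TIPS ether that withstands the hydride, base and Lewis-acid steps ahead, is a weaker π-donor than an alkyl ether (less benzylic ionisation later) and leaves with fluoride at the end.

Step 2
Reactants: 2 3-methoxy-4-(triisopropylsilyloxy)benzaldehyde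
Product: 3 [4-(dimethoxymethyl)-2-methoxyphenoxy]triisopropylsilane (ArG–CH(OMe)2)
Conditions: HC(OMe)3, MeOH, pyridinium p-toluenesulfonate (cat.), rt; NaHCO3 quench
Reagents that add atoms: trimethyl orthoformate, COC(OC)OC; methanol, CO
Why: Acid-catalysed acetalisation with the orthoformate as water scavenger should give the dimethyl acetal that later serves as the C7 oxocarbenium precursor.

Step 3
Reactants: 2 3-methoxy-4-(triisopropylsilyloxy)benzaldehyde
Product: 4 [3-methoxy-4-(triisopropylsilyloxy)phenyl]methanol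
Conditions: NaBH4, MeOH, 0 °C
Reagents that add atoms: none
Why: Borohydride reduction of the aryl aldehyde should give the benzylic alcohol without touching the silyl ether.

Step 4
Reactants: 4 [3-methoxy-4-(triisopropylsilyloxy)phenyl]methanol; 5 methyl 3-bromo-4-hydroxy-5-methoxybenzoate
Product: 6 methyl 3-bromo-5-methoxy-4-[(ArG)methoxy]benzoate
Conditions: PPh3, DIAD, THF, 0 °C to rt
Reagents that add atoms: none
Why: Mitsunobu etherification of the acidic ortho-bromophenol with the benzylic alcohol should form the aryl benzyl ether under neutral conditions, avoiding an unstable para-silyloxybenzyl halide and carbonate-induced desilylation.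

Step 5
Reactants: 6 methyl 3-bromo-5-methoxy-4-[(ArG)methoxy]benzoate
Product: 7 methyl 3-methoxy-5-(2-methoxy-2-oxoethyl)-4-[(ArG)methoxy]benzoate
Conditions: BrZnCH2CO2Me (from methyl bromoacetate and Zn dust, THF), Pd2(dba)3 (2.5 mol %), XPhos (10 mol %), THF, 60 °C
Reagents that add atoms: methyl bromoacetate, BrCC(=O)OC, used as its zinc reagent bromo(2-methoxy-2-oxoethyl)zinc, COC(=O)C[Zn]Br
Why: Negishi-type cross-coupling of the Reformatsky reagent with the aryl bromide (a neutral α-arylation of an acetate) should install the arylacetate while tolerating the benzoate and the silyl ether.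

Step 6
Reactants: 7 methyl 3-methoxy-5-(2-methoxy-2-oxoethyl)-4-[(ArG)methoxy]benzoate
Product: 8 methyl 3-(1-diazo-2-methoxy-2-oxoethyl)-5-methoxy-4-[(ArG)methoxy]benzoate
Conditions: 4-acetamidobenzenesulfonyl azide, DBU, dry MeCN, 0 °C to rt
Reagents that add atoms: 4-acetamidobenzenesulfonyl azide, CC(=O)Nc1ccc(cc1)S(=O)(=O)N=[N+]=[N-]
Why: Regitz diazo transfer to the doubly activated arylacetate methylene should give the donor/acceptor aryldiazoacetate.

Step 7
Reactants: 8 methyl 3-(1-diazo-2-methoxy-2-oxoethyl)-5-methoxy-4-[(ArG)methoxy]benzoate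
Product: 9 dimethyl (2S,3R)-7-methoxy-2-ArG-2,3-dihydro-1-benzofuran-3,5-dicarboxylate (2,3-cis)
Conditions: Rh2(R-PTTL)4 (dirhodium tetrakis[N-phthaloyl-(R)-tert-leucinate], 1 mol %), toluene, −60 °C
Reagents that add atoms: none
Why: Intramolecular 1,5 C–H insertion of the rhodium carbenoid into the electron-rich benzylic ether C–H bond should close the dihydrobenzofuran and create C7″ and C8″ together, the cis relationship being the kinetic outcome of the concerted insertion and the absolute sense coming from the chiral carboxylate ligands.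

Step 8
Reactants: 9 dimethyl (2S,3R)-7-methoxy-2-ArG-2,3-dihydro-1-benzofuran-3,5-dicarboxylate
Product: 10 [(2S,3S)-3-(hydroxymethyl)-7-methoxy-2-ArG-2,3-dihydro-1-benzofuran-5-yl]methanol
Conditions: i-Bu2AlH (6 equiv), CH2Cl2, −78 to 0 °C; aq. potassium sodium tartrate
Reagents that add atoms: none
Why: Low-temperature reduction of both esters with the weakly basic aluminium hydride should remove the epimerisable ester at C8″ at once and so fix the cis arrangement.

Step 9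
Reactants: 10 [(2S,3S)-3-(hydroxymethyl)-7-methoxy-2-ArG-2,3-dihydro-1-benzofuran-5-yl]methanol
Product: 11 (2S,3S)-3-(hydroxymethyl)-7-methoxy-2-ArG-2,3-dihydro-1-benzofuran-5-carbaldehyde
Conditions: activated MnO2 (excess), CH2Cl2, rt
Reagents that add atoms: none
Why: MnO2 should oxidise only the benzylic alcohol on the electron-rich arene and leave the aliphatic primary alcohol untouched.

Step 10
Reactants: 11 (2S,3S)-3-(hydroxymethyl)-7-methoxy-2-ArG-2,3-dihydro-1-benzofuran-5-carbaldehyde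
Product: 12 (2S,3S)-7-methoxy-2-ArG-3-[(triisopropylsilyloxy)methyl]-2,3-dihydro-1-benzofuran-5-carbaldehyde (Ar′–CHO)
Conditions: TIPSOTf, 2,6-lutidine, CH2Cl2, −78 to 0 °C
Reagents that add atoms: triisopropylsilyl trifluoromethanesulfonate, CC(C)[Si](OS(=O)(=O)C(F)(F)F)(C(C)C)C(C)C
Why: Silylation of the hindered primary alcohol with the silyl triflate should mask C9″–OH with the same fluoride-labile group as the phenols.

Step 11
Reactants: 13 (S)-4-benzyloxazolidin-2-one; 14 pent-4-enoyl chloride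
Product: 15 (S)-4-benzyl-3-(pent-4-enoyl)oxazolidin-2-one
Conditions: n-BuLi, THF, −78 °C; then 14, −78 to 0 °C
Reagents that add atoms: none
Why: N-Acylation of the lithiated oxazolidinone should give the imide whose allyl group is the masked C8–C9 aldehyde.

Step 12
Reactants: 12 Ar′–CHO; 15 (S)-4-benzyl-3-(pent-4-enoyl)oxazolidin-2-one
Product: 17 (S)-4-benzyl-3-{(2R)-2-[(S)-hydroxy(Ar′)methyl]pent-4-enoyl}oxazolidin-2-one, via TMS ether 16 (not isolated)
Conditions: MgCl2 (0.2 equiv), Et3N (2 equiv), TMSCl (1.5 equiv), EtOAc, rt; then 1 M HCl/THF 1:5, 0 °C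
Reagents that add atoms: none
Why: The magnesium chloride-catalysed Evans anti-aldol reaction of the chelated Z-enolate with the non-enolisable aryl aldehyde should set C7′ (S) and C8′ under auxiliary control in the anti sense, which is the relationship that becomes the cis-2,3-disubstituted ring B.

Step 13
Reactants: 17 (S)-4-benzyl-3-{(2R)-2-[(S)-hydroxy(Ar′)methyl]pent-4-enoyl}oxazolidin-2-one
Product: 20 (S)-4-benzyl-3-{[(2S,3R)-2-Ar′-5-hydroxytetrahydrofuran-3-yl]carbonyl}oxazolidin-2-one (C5 anomers), via diol 18 (not isolated), via hydroxy aldehyde 19 (not isolated)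
Conditions: OsO4 (2 mol %), NaIO4 (4 equiv), 2,6-lutidine (2 equiv), 1,4-dioxane/H2O 3:1, rt
Reagents that add atoms: osmium tetroxide, O=[Os](=O)(=O)=O, regenerated by sodium periodate, [Na+].[O-]I(=O)(=O)=O
Why: Lemieux–Johnson cleavage of the terminal alkene should unveil the C9 aldehyde, which the C7′ hydroxyl captures as the five-membered lactol, so that ring B is formed with its O–C9 bond in place.

Step 14
Reactants: 20 (S)-4-benzyl-3-{[(2S,3R)-2-Ar′-5-hydroxytetrahydrofuran-3-yl]carbonyl}oxazolidin-2-one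
Product: 22 (S)-4-benzyl-3-{[(2S,3R)-2-Ar′-2,3-dihydrofuran-3-yl]carbonyl}oxazolidin-2-one, via anomeric mesylate 21 (not isolated)
Conditions: MsCl (1.5 equiv), Et3N (4 equiv), CH2Cl2, −40 °C to rt
Reagents that add atoms: none
Why: Anomeric sulfonylation followed by amine-assisted loss of the C8 proton from the incipient cyclic oxocarbenium ion (lactol dehydration to a glycal-type enol ether) should give the C8=C9 enol ether without disturbing C7′ or C8′.

Step 15
Reactants: 22 (S)-4-benzyl-3-{[(2S,3R)-2-Ar′-2,3-dihydrofuran-3-yl]carbonyl}oxazolidin-2-one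
Product: 23 [(2S,3S)-2-Ar′-2,3-dihydrofuran-3-yl]methanol
Conditions: LiBH4 (2 equiv), MeOH (2 equiv), THF, 0 °C
Reagents that add atoms: none
Why: Reductive cleavage of the imide with lithium borohydride should release the C9′ alcohol and the auxiliary while the enol ether and the silyl ethers remain intact.

Step 16
Reactants: 23 [(2S,3S)-2-Ar′-2,3-dihydrofuran-3-yl]methanol; 3 ArG–CH(OMe)2
Product: 26 (1S,3aR,4S,6aS)-1-Ar′-4-ArG-3-methoxytetrahydro-1H,3H-furo[3,4-c]furan (C3 = C9 anomers; both aryl groups endo), via mixed acetal 24 (not isolated), via oxocarbenium ion 25 (not isolated)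
Conditions: 3 (1.5 equiv), TMSOTf (0.2 equiv), CH2Cl2, −78 to −40 °C; Et3N quench at −78 °C
Reagents that add atoms: none
Why: TMSOTf should exchange one methoxy group of 3 for the primary hydroxyl of 23 (mixed acetal 24) and ionise 24 to the E aryl oxocarbenium ion 25, whose C7 is attacked by C8, the β-carbon of the ring B enol ether, the new C9 oxocarbenium ion then being capped by methanol; this is an intramolecular Prins-type (oxocarbenium–enol ether, Mukaiyama-like) cyclisation of the kind known from dihydrofuran-template routes to furofurans. Ring A closes in a 5-(enolexo)-endo-trig mode, with the C7=O+ bond inside the new five-membered ring and the C8=C9 bond outside it. C8 is set by the tether, because the O–C9′H2 link on C8′ can reach only the face of ring B on which it stands, so the ring fusion must be cis and the aryl group already cis on C7′ becomes endo. C7 is set under kinetic control: in the compact transition state the C7=O+ bond of the E ion lies over the C8–C8′ bond, which places the aryl group above ring B (endo, cis to C9), whereas the exo isomer requires the extended arrangement; C9 forms as an anomeric mixture that is irrelevant because the methoxy group is removed in the next step. The step needs C7-endo over C7-exo selectivity and survival of the acid-labile benzylic C–O bonds at C7, C7′ and C7″, which the low temperature, the sub-stoichiometric Lewis acid, the cold amine quench and the weakly donating silyloxyaryl groups should secure.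

Step 17
Reactants: 26 (1S,3aR,4S,6aS)-1-Ar′-4-ArG-3-methoxytetrahydro-1H,3H-furo[3,4-c]furan
Product: 27 (1S,3aS,4S,6aS)-1-Ar′-4-ArG-tetrahydro-1H,3H-furo[3,4-c]furan (tris-TIPS ether of the target)
Conditions: Et3SiH (3 equiv), BF3·OEt2 (1.5 equiv), CH2Cl2, −78 °C; Et3N then aq. NaHCO3 at −78 °C
Reagents that add atoms: none
Why: Ionic hydrogenation of the anomeric methyl acetal (exocyclic C9–OMe ionisation to the bicyclic oxocarbenium ion, hydride transfer from the silane) should turn C9 into a methylene group without creating or touching a stereocentre, the acetal ionising far faster than the benzylic ethers at −78 °C.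

Step 18
Reactants: 27 (1S,3aS,4S,6aS)-1-Ar′-4-ArG-tetrahydro-1H,3H-furo[3,4-c]furan
Product: 28 4-[(1S,3aS,4S,6aS)-4-[(2S,3S)-2-(4-hydroxy-3-methoxyphenyl)-3-(hydroxymethyl)-7-methoxy-2,3-dihydro-1-benzofuran-5-yl]tetrahydro-1H,3H-furo[3,4-c]furan-1-yl]-2-methoxyphenol (CNP0303197.1)
Conditions: Bu4NF (4 equiv), AcOH (4 equiv), THF, 0 °C to rt
Reagents that add atoms: none
Why: Acetic acid-buffered fluoride should cleave the two aryl and the one alkyl TIPS ethers under non-acidic conditions that do not epimerise the endo benzylic ether centres or the cis phenylcoumaran.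

**Compound list**

1 | vanillin (4-hydroxy-3-methoxybenzaldehyde) | COc1cc(C=O)ccc1O | starting material
2 | 3-methoxy-4-(triisopropylsilyloxy)benzaldehyde | COc1cc(C=O)ccc1O[Si](C(C)C)(C(C)C)C(C)C | intermediate
3 | [4-(dimethoxymethyl)-2-methoxyphenoxy]triisopropylsilane | COC(OC)c1ccc(O[Si](C(C)C)(C(C)C)C(C)C)c(OC)c1 | intermediate
4 | [3-methoxy-4-(triisopropylsilyloxy)phenyl]methanol | COc1cc(CO)ccc1O[Si](C(C)C)(C(C)C)C(C)C | intermediate
5 | methyl 3-bromo-4-hydroxy-5-methoxybenzoate | COC(=O)c1cc(Br)c(O)c(OC)c1 | starting material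
6 | methyl 3-bromo-5-methoxy-4-{[3-methoxy-4-(triisopropylsilyloxy)benzyl]oxy}benzoate | COC(=O)c1cc(Br)c(OCc2ccc(O[Si](C(C)C)(C(C)C)C(C)C)c(OC)c2)c(OC)c1 | intermediate
7 | methyl 3-methoxy-5-(2-methoxy-2-oxoethyl)-4-{[3-methoxy-4-(triisopropylsilyloxy)benzyl]oxy}benzoate | COC(=O)Cc1cc(C(=O)OC)cc(OC)c1OCc1ccc(O[Si](C(C)C)(C(C)C)C(C)C)c(OC)c1 | intermediate
8 | methyl 3-(1-diazo-2-methoxy-2-oxoethyl)-5-methoxy-4-{[3-methoxy-4-(triisopropylsilyloxy)benzyl]oxy}benzoate | COC(=O)C(=[N+]=[N-])c1cc(C(=O)OC)cc(OC)c1OCc1ccc(O[Si](C(C)C)(C(C)C)C(C)C)c(OC)c1 | intermediate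
9 | dimethyl (2S,3R)-7-methoxy-2-[3-methoxy-4-(triisopropylsilyloxy)phenyl]-2,3-dihydro-1-benzofuran-3,5-dicarboxylate (cis) | COC(=O)c1cc(OC)c2c(c1)[C@@H](C(=O)OC)[C@@H](c1ccc(O[Si](C(C)C)(C(C)C)C(C)C)c(OC)c1)O2 | intermediate
10 | [(2S,3S)-3-(hydroxymethyl)-7-methoxy-2-[3-methoxy-4-(triisopropylsilyloxy)phenyl]-2,3-dihydro-1-benzofuran-5-yl]methanol (cis) | OCc1cc(OC)c2c(c1)[C@@H](CO)[C@@H](c1ccc(O[Si](C(C)C)(C(C)C)C(C)C)c(OC)c1)O2 | intermediate
11 | (2S,3S)-3-(hydroxymethyl)-7-methoxy-2-[3-methoxy-4-(triisopropylsilyloxy)phenyl]-2,3-dihydro-1-benzofuran-5-carbaldehyde | O=Cc1cc(OC)c2c(c1)[C@@H](CO)[C@@H](c1ccc(O[Si](C(C)C)(C(C)C)C(C)C)c(OC)c1)O2 | intermediate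
12 | (2S,3S)-7-methoxy-2-[3-methoxy-4-(triisopropylsilyloxy)phenyl]-3-[(triisopropylsilyloxy)methyl]-2,3-dihydro-1-benzofuran-5-carbaldehyde (Ar′–CHO) | O=Cc1cc(OC)c2c(c1)[C@@H](CO[Si](C(C)C)(C(C)C)C(C)C)[C@@H](c1ccc(O[Si](C(C)C)(C(C)C)C(C)C)c(OC)c1)O2 | intermediate
13 | (S)-4-benzyloxazolidin-2-one | O=C1OC[C@H](Cc2ccccc2)N1 | starting material
14 | pent-4-enoyl chloride | C=CCCC(Cl)=O | starting material
15 | (S)-4-benzyl-3-(pent-4-enoyl)oxazolidin-2-one | C=CCCC(=O)N1C(=O)OC[C@@H]1Cc1ccccc1 | intermediate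
16 | O-trimethylsilyl ether of 17 (not isolated) | O=C([C@H](CC=C)[C@H](O[Si](C)(C)C)c1cc(OC)c2c(c1)[C@@H](CO[Si](C(C)C)(C(C)C)C(C)C)[C@@H](c1ccc(O[Si](C(C)C)(C(C)C)C(C)C)c(OC)c1)O2)N1C(=O)OC[C@@H]1Cc1ccccc1 | intermediate
17 | (S)-4-benzyl-3-{(2R)-2-[(S)-hydroxy(Ar′)methyl]pent-4-enoyl}oxazolidin-2-one (anti aldol) | O=C([C@H](CC=C)[C@H](O)c1cc(OC)c2c(c1)[C@@H](CO[Si](C(C)C)(C(C)C)C(C)C)[C@@H](c1ccc(O[Si](C(C)C)(C(C)C)C(C)C)c(OC)c1)O2)N1C(=O)OC[C@@H]1Cc1ccccc1 | intermediate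
18 | (S)-4-benzyl-3-{(2R)-4,5-dihydroxy-2-[(S)-hydroxy(Ar′)methyl]pentanoyl}oxazolidin-2-one (C4 epimers; not isolated) | O=C([C@H](CC(O)CO)[C@H](O)c1cc(OC)c2c(c1)[C@@H](CO[Si](C(C)C)(C(C)C)C(C)C)[C@@H](c1ccc(O[Si](C(C)C)(C(C)C)C(C)C)c(OC)c1)O2)N1C(=O)OC[C@@H]1Cc1ccccc1 | intermediate
19 | (S)-4-benzyl-3-{(2R)-2-[(S)-hydroxy(Ar′)methyl]-4-oxobutanoyl}oxazolidin-2-one (not isolated) | O=C([C@H](CC=O)[C@H](O)c1cc(OC)c2c(c1)[C@@H](CO[Si](C(C)C)(C(C)C)C(C)C)[C@@H](c1ccc(O[Si](C(C)C)(C(C)C)C(C)C)c(OC)c1)O2)N1C(=O)OC[C@@H]1Cc1ccccc1 | intermediate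
20 | (S)-4-benzyl-3-{[(2S,3R)-2-Ar′-5-hydroxytetrahydrofuran-3-yl]carbonyl}oxazolidin-2-one (C5 anomers; Ar′ and carbonyl cis) | O=C([C@@H]1CC(O)O[C@@H]1c2cc(OC)c3c(c2)[C@@H](CO[Si](C(C)C)(C(C)C)C(C)C)[C@@H](c2ccc(O[Si](C(C)C)(C(C)C)C(C)C)c(OC)c2)O3)N1C(=O)OC[C@@H]1Cc1ccccc1 | intermediate
21 | anomeric methanesulfonate of 20 (not isolated) | O=C([C@@H]1CC(OS(C)(=O)=O)O[C@@H]1c2cc(OC)c3c(c2)[C@@H](CO[Si](C(C)C)(C(C)C)C(C)C)[C@@H](c2ccc(O[Si](C(C)C)(C(C)C)C(C)C)c(OC)c2)O3)N1C(=O)OC[C@@H]1Cc1ccccc1 | intermediate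
22 | (S)-4-benzyl-3-{[(2S,3R)-2-Ar′-2,3-dihydrofuran-3-yl]carbonyl}oxazolidin-2-one | O=C([C@@H]1C=CO[C@@H]1c2cc(OC)c3c(c2)[C@@H](CO[Si](C(C)C)(C(C)C)C(C)C)[C@@H](c2ccc(O[Si](C(C)C)(C(C)C)C(C)C)c(OC)c2)O3)N1C(=O)OC[C@@H]1Cc1ccccc1 | intermediate
23 | [(2S,3S)-2-Ar′-2,3-dihydrofuran-3-yl]methanol (cis) | OC[C@@H]1C=CO[C@@H]1c2cc(OC)c3c(c2)[C@@H](CO[Si](C(C)C)(C(C)C)C(C)C)[C@@H](c2ccc(O[Si](C(C)C)(C(C)C)C(C)C)c(OC)c2)O3 | intermediate
24 | mixed acetal ArG–CH(OMe)–O–CH2–[(2S,3S)-2-Ar′-2,3-dihydrofuran-3-yl] (acetal carbon epimers; not isolated) | COC(OC[C@@H]1C=CO[C@@H]1c2cc(OC)c3c(c2)[C@@H](CO[Si](C(C)C)(C(C)C)C(C)C)[C@@H](c2ccc(O[Si](C(C)C)(C(C)C)C(C)C)c(OC)c2)O3)c1ccc(O[Si](C(C)C)(C(C)C)C(C)C)c(OC)c1 | intermediate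
25 | (E)-oxocarbenium ion ArG–CH=O(+)–CH2–[(2S,3S)-2-Ar′-2,3-dihydrofuran-3-yl] triflate (not isolated) | COc1cc(/C=[O+]/C[C@@H]2C=CO[C@@H]2c2cc(OC)c3c(c2)[C@@H](CO[Si](C(C)C)(C(C)C)C(C)C)[C@@H](c2ccc(O[Si](C(C)C)(C(C)C)C(C)C)c(OC)c2)O3)ccc1O[Si](C(C)C)(C(C)C)C(C)C.[O-]S(=O)(=O)C(F)(F)F | intermediate
26 | (1S,3aR,4S,6aS)-1-Ar′-4-ArG-3-methoxytetrahydro-1H,3H-furo[3,4-c]furan (C3 anomers; lignan C9 methyl acetal, aryl groups on C7 and C7′ endo) | COc1cc([C@H]2OC[C@@H]3[C@H]2C(OC)O[C@@H]3c2cc(OC)c3c(c2)[C@@H](CO[Si](C(C)C)(C(C)C)C(C)C)[C@@H](c2ccc(O[Si](C(C)C)(C(C)C)C(C)C)c(OC)c2)O3)ccc1O[Si](C(C)C)(C(C)C)C(C)C | intermediate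
27 | (1S,3aS,4S,6aS)-1-Ar′-4-ArG-tetrahydro-1H,3H-furo[3,4-c]furan (tris-TIPS ether of the target) | COc1cc([C@H]2OC[C@@H]3[C@H]2CO[C@@H]3c2cc(OC)c3c(c2)[C@@H](CO[Si](C(C)C)(C(C)C)C(C)C)[C@@H](c2ccc(O[Si](C(C)C)(C(C)C)C(C)C)c(OC)c2)O3)ccc1O[Si](C(C)C)(C(C)C)C(C)C | intermediate
28 | 4-[(1S,3aS,4S,6aS)-4-[(2S,3S)-2-(4-hydroxy-3-methoxyphenyl)-3-(hydroxymethyl)-7-methoxy-2,3-dihydro-1-benzofuran-5-yl]tetrahydro-1H,3H-furo[3,4-c]furan-1-yl]-2-methoxyphenol (CNP0303197.1) | COc1cc([C@H]2OC[C@@H]3[C@H]2CO[C@@H]3c2cc(OC)c3c(c2)[C@@H](CO)[C@@H](c2ccc(O)c(OC)c2)O3)ccc1O | target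

**Step count and risks**

Total steps: 18. Longest linear sequence: 16 steps (steps 1, 3 to 10 and 12 to 18).

Steps most likely to fail:

1. Step 16 (key step). What may go wrong:
   - closure through the extended transition state, giving the C7-exo aryl series;
   - protonation of the ring B enol ether before C–C bond formation;
   - Lewis-acid ionisation of the benzylic C7′–O or C7″–O bonds, with loss of the cis relationships.

   Fallback, forming the same C7–C8 bond by rhodium carbenoid C–H insertion instead of a cationic closure; it sets out from 23 (with 4) and returns at 27. Alcohol 4 would be converted with CBr4/PPh3 (CH2Cl2, 0 °C) into 4-(bromomethyl)-2-methoxy-1-(triisopropylsilyloxy)benzene F1, used at once to alkylate the sodium alkoxide of 23 (NaH, THF/DMF, 0 °C) to the ArG-methyl ether of 23 F2. Buffered C5H5NH[CrO3Cl] (pyridinium chlorochromate, NaOAc, CH2Cl2) would oxidise the enol ether to the cis γ-lactone F3. LiN(SiMe3)2 and 2,2,2-trifluoroethyl trifluoroacetate (THF, −78 °C) would give the α-trifluoroacetyl lactone F4, and MsN3/Et3N (MeCN) the α-diazo lactone F5 by detrifluoroacetylative diazo transfer. Rh2(OAc)4 (CH2Cl2, rt) should insert the C8 carbenoid into the benzylic C7–H bond (1,5-insertion, cis fusion enforced, endo aryl expected) to give the furofuranone F6. i-Bu2AlH (CH2Cl2, −78 °C) would give the lactol F7, which Et3SiH/BF3·OEt2 (−78 °C) reduces to 27.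

2. Step 17. What may go wrong: ionisation of the benzylic C7–O or C7′–O ether bonds in competition with the anomeric C9–OMe bond, leading to epimerisation towards the exo aryl series or to reductive ring opening.

   Fallback, replacing the ionic hydrogenation by ring opening and SN2 reclosure; it sets out from 26 and returns at 27. Mild hydrolysis (AcOH/H2O/THF, 40 °C) would give the lactol F8. NaBH4 (MeOH, 0 °C) would reduce its open form to the 1,4-diol F9 (primary C9–OH, benzylic C7′–OH). TsCl/pyridine (0 °C) would sulfonylate only the primary hydroxyl to the tosylate F10. NaH (THF, 0 °C) would then let the C7′ alkoxide displace the C9 tosylate (5-exo-tet, C7′ configuration retained) to give 27.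

3. Step 14. What may go wrong: amine-mediated epimerisation at C8′, or migration of the C8=C9 double bond into conjugation with the imide carbonyl, while the enol ether is being formed next to the acidifying carbonyl group.

   Fallback, removing the carbonyl group before the enol ether is made; it sets out from 17 and returns at 23. LiBH4 (MeOH, THF, 0 °C) would give the diol (2S)-2-[(S)-hydroxy(Ar′)methyl]pent-4-en-1-ol F11. PivCl/pyridine (CH2Cl2, −20 °C) would acylate only the primary hydroxyl to the pivalate F12. OsO4/NaIO4/2,6-lutidine would give the lactol pivalate F13, and MsCl/Et3N the dihydrofuran pivalate F14. i-Bu2AlH (CH2Cl2, −78 °C) would cleave the ester to 23.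

**Further compounds**

F1 | step 16 | 4-(bromomethyl)-2-methoxy-1-(triisopropylsilyloxy)benzene | COc1cc(CBr)ccc1O[Si](C(C)C)(C(C)C)C(C)C
F2 | step 16 | (2S,3S)-2-Ar′-3-{[(ArG)methoxy]methyl}-2,3-dihydrofuran | COc1cc(COC[C@@H]2C=CO[C@@H]2c2cc(OC)c3c(c2)[C@@H](CO[Si](C(C)C)(C(C)C)C(C)C)[C@@H](c2ccc(O[Si](C(C)C)(C(C)C)C(C)C)c(OC)c2)O3)ccc1O[Si](C(C)C)(C(C)C)C(C)C
F3 | step 16 | cis-5-Ar′-4-{[(ArG)methoxy]methyl}dihydrofuran-2(3H)-one | COc1cc(COC[C@@H]2CC(=O)O[C@@H]2c2cc(OC)c3c(c2)[C@@H](CO[Si](C(C)C)(C(C)C)C(C)C)[C@@H](c2ccc(O[Si](C(C)C)(C(C)C)C(C)C)c(OC)c2)O3)ccc1O[Si](C(C)C)(C(C)C)C(C)C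
F4 | step 16 | 3-(trifluoroacetyl) derivative of lactone F3 (C3 epimers) | COc1cc(COC[C@@H]2C(C(=O)C(F)(F)F)C(=O)O[C@@H]2c2cc(OC)c3c(c2)[C@@H](CO[Si](C(C)C)(C(C)C)C(C)C)[C@@H](c2ccc(O[Si](C(C)C)(C(C)C)C(C)C)c(OC)c2)O3)ccc1O[Si](C(C)C)(C(C)C)C(C)C
F5 | step 16 | 3-diazo derivative of lactone F3 | COc1cc(COC[C@@H]2C(=[N+]=[N-])C(=O)O[C@@H]2c2cc(OC)c3c(c2)[C@@H](CO[Si](C(C)C)(C(C)C)C(C)C)[C@@H](c2ccc(O[Si](C(C)C)(C(C)C)C(C)C)c(OC)c2)O3)ccc1O[Si](C(C)C)(C(C)C)C(C)C
F6 | step 16 | C9-oxo analogue of 27 (furofuranone; aryl groups on C7 and C7′ endo) | COc1cc([C@H]2OC[C@@H]3[C@H]2C(=O)O[C@@H]3c2cc(OC)c3c(c2)[C@@H](CO[Si](C(C)C)(C(C)C)C(C)C)[C@@H](c2ccc(O[Si](C(C)C)(C(C)C)C(C)C)c(OC)c2)O3)ccc1O[Si](C(C)C)(C(C)C)C(C)C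
F7 | step 16 | C9-hydroxy analogue of 27 (lactol, anomers) | COc1cc([C@H]2OC[C@@H]3[C@H]2C(O)O[C@@H]3c2cc(OC)c3c(c2)[C@@H](CO[Si](C(C)C)(C(C)C)C(C)C)[C@@H](c2ccc(O[Si](C(C)C)(C(C)C)C(C)C)c(OC)c2)O3)ccc1O[Si](C(C)C)(C(C)C)C(C)C
F8 | step 17 | C9-hydroxy analogue of 27 (lactol, anomers) | COc1cc([C@H]2OC[C@@H]3[C@H]2C(O)O[C@@H]3c2cc(OC)c3c(c2)[C@@H](CO[Si](C(C)C)(C(C)C)C(C)C)[C@@H](c2ccc(O[Si](C(C)C)(C(C)C)C(C)C)c(OC)c2)O3)ccc1O[Si](C(C)C)(C(C)C)C(C)C
F9 | step 17 | all-cis 2-ArG-3-(hydroxymethyl)-4-[(S)-hydroxy(Ar′)methyl]tetrahydrofuran (ring B opened diol) | COc1cc([C@H]2OC[C@@H]([C@H](O)c3cc(OC)c4c(c3)[C@@H](CO[Si](C(C)C)(C(C)C)C(C)C)[C@@H](c3ccc(O[Si](C(C)C)(C(C)C)C(C)C)c(OC)c3)O4)[C@H]2CO)ccc1O[Si](C(C)C)(C(C)C)C(C)C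
F10 | step 17 | primary 4-methylbenzenesulfonate of diol F9 | COc1cc([C@H]2OC[C@@H]([C@H](O)c3cc(OC)c4c(c3)[C@@H](CO[Si](C(C)C)(C(C)C)C(C)C)[C@@H](c3ccc(O[Si](C(C)C)(C(C)C)C(C)C)c(OC)c3)O4)[C@H]2COS(=O)(=O)c2ccc(C)cc2)ccc1O[Si](C(C)C)(C(C)C)C(C)C
F11 | step 14 | (2S)-2-[(S)-hydroxy(Ar′)methyl]pent-4-en-1-ol | OC[C@H](CC=C)[C@H](O)c1cc(OC)c2c(c1)[C@@H](CO[Si](C(C)C)(C(C)C)C(C)C)[C@@H](c1ccc(O[Si](C(C)C)(C(C)C)C(C)C)c(OC)c1)O2
F12 | step 14 | (2S)-2-[(S)-hydroxy(Ar′)methyl]pent-4-en-1-yl pivalate | CC(C)(C)C(=O)OC[C@H](CC=C)[C@H](O)c1cc(OC)c2c(c1)[C@@H](CO[Si](C(C)C)(C(C)C)C(C)C)[C@@H](c1ccc(O[Si](C(C)C)(C(C)C)C(C)C)c(OC)c1)O2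
F13 | step 14 | [cis-2-Ar′-5-hydroxytetrahydrofuran-3-yl]methyl pivalate (C5 anomers) | CC(C)(C)C(=O)OC[C@@H]1CC(O)O[C@@H]1c2cc(OC)c3c(c2)[C@@H](CO[Si](C(C)C)(C(C)C)C(C)C)[C@@H](c2ccc(O[Si](C(C)C)(C(C)C)C(C)C)c(OC)c2)O3
F14 | step 14 | [(2S,3S)-2-Ar′-2,3-dihydrofuran-3-yl]methyl pivalate | CC(C)(C)C(=O)OC[C@@H]1C=CO[C@@H]1c2cc(OC)c3c(c2)[C@@H](CO[Si](C(C)C)(C(C)C)C(C)C)[C@@H](c2ccc(O[Si](C(C)C)(C(C)C)C(C)C)c(OC)c2)O3
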